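**Plan**

- Retrosynthesis: the four O-benzyl bonds are cut first, then the C4''–C4a'' and O1''–C2'' bonds of the pyranone (ring C) of unit 2 (the 4-hydroxyphenyl flavone), then the C8–C8'' biaryl bond to unit 1 (the 4-methoxyphenyl flavone).
- Enabling feature: C8'' of unit 2 lies between C7''–O and C8a''–O1'' and para to C5''–O. Before ring C exists, ring A of unit 2 is therefore a 2,6-dihydroxy-4-alkoxyphenyl group on C8 of unit 1, mirror-symmetric about the biaryl bond. With the para oxygen benzylated, pyranone closure can only give the 8''-linked flavone.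
- Forward order: acacetin supplies rings A, B and C of unit 1 and is benzylated and iodinated at C8. Phloroglucinol is turned into a 2,6-bis(MOM)-4-benzyloxyphenyl boronate. Suzuki coupling makes C8–C8'', the MOM groups are removed, a thermal annulation with an aroylacetic ester closes ring C of unit 2, and hydrogenolysis frees the phenols.
- Stereochemistry: the target has no stereocentre. The 8–8'' axis becomes stereogenic only in the annulation and is formed without control.

Key step: step 9

Remark: the target SMILES carries no stereodescriptor, so the hindered 8–8'' axis is treated as unspecified and the route is expected to deliver the racemic atropisomers.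

**Route**

Step 1
Reactants: 1 acacetin
Product: 2 5,7-bis(benzyloxy)-2-(4-methoxyphenyl)-4H-chromen-4-one
Conditions: BnBr (3 equiv), K2CO3, DMF, 80 °C
Reagents that add atoms: benzyl bromide BrCc1ccccc1
Why: Williamson etherification, in which the 7-hydroxyl reacts readily and the chelated 5-hydroxyl is driven to completion by excess halide and heat in DMF.

Step 2
Reactants: 2 5,7-bis(benzyloxy)-2-(4-methoxyphenyl)-4H-chromen-4-one
Product: 3 5,7-bis(benzyloxy)-8-iodo-2-(4-methoxyphenyl)-4H-chromen-4-one
Conditions: NIS (1.1 equiv), TFA (cat.), MeCN/CH2Cl2, 0 °C to rt, dark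
Reagents that add atoms: N-iodosuccinimide O=C1CCC(=O)N1I
Why: Electrophilic aromatic iodination, which in 5,7-dialkoxyflavones should go to C8 (ortho to O7, para to O5) because C6 is shielded by two benzyloxy groups and the anisyl ring is deactivated by conjugation with the pyranone.

Step 3
Reactants: 4 phloroglucinol
Product: 5 3,5-bis(methoxymethoxy)phenol
Conditions: NaH (2.0 equiv), DMF, 0 °C; MOMCl (2.0 equiv), 0 °C to rt; chromatography
Reagents that add atoms: chloromethyl methyl ether COCCl
Why: Statistical Williamson-type O-alkylation with a hard electrophile that favours O- over C-alkylation, the bis-ether being separated from the mono- and tris-ethers.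

Step 4
Reactants: 5 3,5-bis(methoxymethoxy)phenol
Product: 6 1-(benzyloxy)-3,5-bis(methoxymethoxy)benzene
Conditions: BnBr, K2CO3, DMF, rt to 50 °C
Reagents that add atoms: benzyl bromide BrCc1ccccc1
Why: Williamson etherification of the single remaining phenol, which fixes the oxygen that must stay blocked in the annulation.

Step 5
Reactants: 6 1-(benzyloxy)-3,5-bis(methoxymethoxy)benzene
Product: 8 2-[4-(benzyloxy)-2,6-bis(methoxymethoxy)phenyl]-4,4,5,5-tetramethyl-1,3,2-dioxaborolane, via aryllithium 7 (not isolated)
Conditions: n-BuLi (1.1 equiv), THF, 0 °C, 1 h; i-PrOBpin, −78 °C to rt; H2O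
Reagents that add atoms: 2-isopropoxy-4,4,5,5-tetramethyl-1,3,2-dioxaborolane CC(C)OB1OC(C)(C)C(C)(C)O1
Why: Directed ortho-metalation at the carbon between the two MOM ethers, the doubly coordinated and most acidic site, followed by borate trapping of the aryllithium.

Step 6
Reactants: 3 5,7-bis(benzyloxy)-8-iodo-2-(4-methoxyphenyl)-4H-chromen-4-one; 8 2-[4-(benzyloxy)-2,6-bis(methoxymethoxy)phenyl]-4,4,5,5-tetramethyl-1,3,2-dioxaborolane
Product: 9 5,7-bis(benzyloxy)-8-[4-(benzyloxy)-2,6-bis(methoxymethoxy)phenyl]-2-(4-methoxyphenyl)-4H-chromen-4-one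
Conditions: Pd(OAc)2 (5 mol%), SPhos (10 mol%), K3PO4, 8 (1.8 equiv), toluene/H2O (10:1), 100 °C
Reagents that add atoms: none
Why: Suzuki–Miyaura cross-coupling, in which zerovalent palladium carrying the bulky electron-rich dialkylbiarylphosphine should add to the hindered iodide and still eliminate the tetra-ortho-substituted biaryl, with excess boronate offsetting protodeboronation.

Step 7
Reactants: 9 5,7-bis(benzyloxy)-8-[4-(benzyloxy)-2,6-bis(methoxymethoxy)phenyl]-2-(4-methoxyphenyl)-4H-chromen-4-one
Product: 10 5,7-bis(benzyloxy)-8-[4-(benzyloxy)-2,6-dihydroxyphenyl]-2-(4-methoxyphenyl)-4H-chromen-4-one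
Conditions: conc. HCl (cat.), MeOH/THF (1:1), 45 °C
Reagents that add atoms: none
Why: Acid-catalysed acetal exchange with methanol removes both MOM ethers while the benzyl ethers, the methyl ether and the chromone are inert to dilute acid.

Step 8
Reactants: 11 4'-benzyloxyacetophenone; 12 diethyl carbonate
Product: 13 ethyl 3-[4-(benzyloxy)phenyl]-3-oxopropanoate
Conditions: NaH (2.5 equiv), THF, reflux; aq. HCl, 0 °C
Reagents that add atoms: none
Why: Crossed Claisen condensation of the ketone enolate with the non-enolisable carbonate, driven by deprotonation of the β-keto ester formed.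

Step 9
Reactants: 10 5,7-bis(benzyloxy)-8-[4-(benzyloxy)-2,6-dihydroxyphenyl]-2-(4-methoxyphenyl)-4H-chromen-4-one; 13 ethyl 3-[4-(benzyloxy)phenyl]-3-oxopropanoate
Product: 16 5,7-bis(benzyloxy)-8-{5-(benzyloxy)-2-[4-(benzyloxy)phenyl]-7-hydroxy-4-oxo-4H-chromen-8-yl}-2-(4-methoxyphenyl)-4H-chromen-4-one, via aroylketene 14 (not isolated), via aryl 1,3-diketone 15 (not isolated)
Conditions: 13 (2.5 equiv, added in portions), Ph2O, 240–250 °C, N2 sweep to remove EtOH and H2O, 1–2 h
Reagents that add atoms: none
Why: On heating, keto ester 13 loses ethanol to give aroylketene 14, which C-acylates the free dihydroxyphenyl ring of 10 at C3 (equivalent to C5), ortho to one hydroxyl and to the benzyloxy group and para to the other hydroxyl, to give the chelated aryl 1,3-diketone 15. The hydroxyl next to the biaryl carbon then adds to the aryl ketone carbonyl in a 6-exo-trig closure and loss of water gives the pyranone, so C4''–C4a'' and O1''–C2'' form and ring C of unit 2 closes in one operation. The closest known reaction is the Mentzer pyrone synthesis, the thermal condensation of phloroglucinol-type phenols with aroylacetic esters to 5,7-dioxygenated flavones. No stereocentre is created; the 8–8'' axis becomes stereogenic here and forms without control. The step needs a chromone rather than a 4-arylcoumarin, which the acid-free thermal ketene pathway secures, and an 8''- rather than a 6''-linkage, which follows because the ring is symmetric about the biaryl bond and its para oxygen is benzylated, leaving only the two equivalent hydroxyls beside the biaryl carbon to close. All hydroxyls of unit 1 are benzylated, so the only other nucleophile is the second hydroxyl of the ring, which ends as the free 7''-hydroxyl.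

Step 10
Reactants: 16 5,7-bis(benzyloxy)-8-{5-(benzyloxy)-2-[4-(benzyloxy)phenyl]-7-hydroxy-4-oxo-4H-chromen-8-yl}-2-(4-methoxyphenyl)-4H-chromen-4-one
Product: 17 5,7-dihydroxy-8-[5,7-dihydroxy-2-(4-hydroxyphenyl)-4-oxo-4H-chromen-8-yl]-2-(4-methoxyphenyl)-4H-chromen-4-one
Conditions: H2 (1 atm), 10% Pd/C, THF/MeOH (1:1), rt
Reagents that add atoms: none
Why: Catalytic hydrogenolysis cleaves the four benzyl aryl ethers, while the aryl methyl ether is inert and the conjugated chromone C2–C3 bonds should resist reduction at atmospheric pressure.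

**Compound list**

1 | acacetin (5,7-dihydroxy-2-(4-methoxyphenyl)-4H-chromen-4-one) | COc1ccc(cc1)-c1cc(=O)c2c(O)cc(O)cc2o1 | starting material
2 | 5,7-bis(benzyloxy)-2-(4-methoxyphenyl)-4H-chromen-4-one | COc1ccc(cc1)-c1cc(=O)c2c(OCc3ccccc3)cc(OCc3ccccc3)cc2o1 | intermediate
3 | 5,7-bis(benzyloxy)-8-iodo-2-(4-methoxyphenyl)-4H-chromen-4-one | COc1ccc(cc1)-c1cc(=O)c2c(OCc3ccccc3)cc(OCc3ccccc3)c(I)c2o1 | intermediate
4 | phloroglucinol | Oc1cc(O)cc(O)c1 | starting material
5 | 3,5-bis(methoxymethoxy)phenol | COCOc1cc(O)cc(OCOC)c1 | intermediate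
6 | 1-(benzyloxy)-3,5-bis(methoxymethoxy)benzene | COCOc1cc(OCc2ccccc2)cc(OCOC)c1 | intermediate
7 | [4-(benzyloxy)-2,6-bis(methoxymethoxy)phenyl]lithium (formed in the flask) | [Li]c1c(OCOC)cc(OCc2ccccc2)cc1OCOC | intermediate
8 | 2-[4-(benzyloxy)-2,6-bis(methoxymethoxy)phenyl]-4,4,5,5-tetramethyl-1,3,2-dioxaborolane | COCOc1cc(OCc2ccccc2)cc(OCOC)c1B1OC(C)(C)C(C)(C)O1 | intermediate
9 | 5,7-bis(benzyloxy)-8-[4-(benzyloxy)-2,6-bis(methoxymethoxy)phenyl]-2-(4-methoxyphenyl)-4H-chromen-4-one | COc1ccc(cc1)-c1cc(=O)c2c(OCc3ccccc3)cc(OCc3ccccc3)c(-c3c(OCOC)cc(OCc4ccccc4)cc3OCOC)c2o1 | intermediate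
10 | 5,7-bis(benzyloxy)-8-[4-(benzyloxy)-2,6-dihydroxyphenyl]-2-(4-methoxyphenyl)-4H-chromen-4-one | COc1ccc(cc1)-c1cc(=O)c2c(OCc3ccccc3)cc(OCc3ccccc3)c(-c3c(O)cc(OCc4ccccc4)cc3O)c2o1 | intermediate
11 | 4'-benzyloxyacetophenone (1-[4-(benzyloxy)phenyl]ethan-1-one) | CC(=O)c1ccc(OCc2ccccc2)cc1 | starting material
12 | diethyl carbonate | CCOC(=O)OCC | starting material
13 | ethyl 3-[4-(benzyloxy)phenyl]-3-oxopropanoate | CCOC(=O)CC(=O)c1ccc(OCc2ccccc2)cc1 | intermediate
14 | 3-[4-(benzyloxy)phenyl]-3-oxoprop-1-en-1-one (aroylketene, formed in the flask) | O=C=CC(=O)c1ccc(OCc2ccccc2)cc1 | intermediate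
15 | 5,7-bis(benzyloxy)-8-{4-(benzyloxy)-3-[3-(4-(benzyloxy)phenyl)-3-oxopropanoyl]-2,6-dihydroxyphenyl}-2-(4-methoxyphenyl)-4H-chromen-4-one (formed in the flask) | COc1ccc(cc1)-c1cc(=O)c2c(OCc3ccccc3)cc(OCc3ccccc3)c(-c3c(O)cc(OCc4ccccc4)c(C(=O)CC(=O)c4ccc(OCc5ccccc5)cc4)c3O)c2o1 | intermediate
16 | 5,7-bis(benzyloxy)-8-{5-(benzyloxy)-2-[4-(benzyloxy)phenyl]-7-hydroxy-4-oxo-4H-chromen-8-yl}-2-(4-methoxyphenyl)-4H-chromen-4-one | COc1ccc(cc1)-c1cc(=O)c2c(OCc3ccccc3)cc(OCc3ccccc3)c(-c3c(O)cc(OCc4ccccc4)c4c(=O)cc(-c5ccc(OCc6ccccc6)cc5)oc34)c2o1 | intermediate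
17 | 5,7-dihydroxy-8-[5,7-dihydroxy-2-(4-hydroxyphenyl)-4-oxo-4H-chromen-8-yl]-2-(4-methoxyphenyl)-4H-chromen-4-one (CNP0322111.0) | COc1ccc(-c2cc(=O)c3c(O)cc(O)c(-c4c(O)cc(O)c5c(=O)cc(-c6ccc(O)cc6)oc45)c3o2)cc1 | target

**Step count and risks**

Total step count: 10. Longest linear sequence: 7 steps (steps 3, 4, 5, 6, 7, 9, 10, from phloroglucinol).

Steps most likely to fail:

Step 9. Several processes could divert the annulation:
- the ketene may be taken up by oxygen, leaving an aryl β-keto ester that does not rearrange or that drifts to the 4-arylcoumarin;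
- benzyl groups may migrate or be lost at 240 °C in the presence of free phenols;
- C-acylation may be slow beside the hindered biaryl axis while the keto ester self-condenses;
- a second annulation may start at C6'' with the remaining hydroxyl.

The fallback builds the same ring stepwise at low temperature. It sets out from 10 and rejoins the route at 15. Friedel–Crafts C-acetylation of 10 (Ac2O, BF3·OEt2, EtOAc, rt) at the same ring carbon should give the acetophenone 8-[3-acetyl-4-(benzyloxy)-2,6-dihydroxyphenyl]-5,7-bis(benzyloxy)-2-(4-methoxyphenyl)-4H-chromen-4-one F1. Its lithium polyanion (LiHMDS, 4.5 equiv, THF, −78 °C) is C-aroylated with commercial 4-(benzyloxy)benzoyl chloride to give the 1,3-diketone 15, now isolated. Cyclodehydration with TsOH in toluene at 80 °C then gives 16.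

Step 6. Protodeboronation of the 2,6-dioxygenated arylboronate under aqueous base may outrun transmetalation onto the hindered arylpalladium iodide, and the iodide may be reduced instead of coupled. The fallback is a base-free Negishi coupling. It sets out from 6 and rejoins the route at 9. Lithiation as in step 5 gives 7, and ZnCl2 in THF converts it into [4-(benzyloxy)-2,6-bis(methoxymethoxy)phenyl]zinc chloride F2. This is coupled with iodide 3 using Pd(OAc)2/SPhos in THF at 60 °C to give 9.

Step 10. Hydrogen may add to the C2–C3 double bond of either chromone, or the hydrogenolysis may stall at partly benzylated material as solubility drops. The fallback is a Lewis-acid debenzylation with a cation scavenger. It sets out from 16 and arrives at 17. BCl3 with pentamethylbenzene in CH2Cl2 at −78 °C cleaves the benzyl ethers and leaves the non-chelated 4'-methyl ether. This fallback makes no new compound (F0).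

**Further compounds**

F1 | step 9 | 8-[3-acetyl-4-(benzyloxy)-2,6-dihydroxyphenyl]-5,7-bis(benzyloxy)-2-(4-methoxyphenyl)-4H-chromen-4-one | COc1ccc(cc1)-c1cc(=O)c2c(OCc3ccccc3)cc(OCc3ccccc3)c(-c3c(O)cc(OCc4ccccc4)c(C(C)=O)c3O)c2o1
F2 | step 6 | [4-(benzyloxy)-2,6-bis(methoxymethoxy)phenyl]zinc chloride | Cl[Zn]c1c(OCOC)cc(OCc2ccccc2)cc1OCOC
F0 | step 10 | none | none
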